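## Retrosynthetic overview

1. **Feature used:** in the ten-membered ring C1–C10 (germacrane numbering), C7–C8 joins the β-carbon of the α-methylene-γ-butyrolactone (ring O–C12–C11–C7–C6, exocyclic C13) to the first carbon of the trans-8,9-diol. The ring is cut there, between two stereocentres.
2. **Key step:** C8 is an α-oxy radical generated from a carboxylic acid, and C7/C11/C13 are a 3-(phenylsulfonylmethyl)butenolide. Addition–fragmentation closes the carbocycle, sets C7 and C8, and unveils C11=C13 in one operation.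
3. **C8–C9:** these come from L-threitol acetonide used as a chiral 1,2-diyl. Both CH2OH carbons are oxidised and lost as CO2, the first in an intermolecular Ni-electrocatalytic alkenylation (C9–C10) and the second in the ring closure (C7–C8). The dioxolane relays the configuration.
4. **Arc C1–C7:** (S)-hex-1-en-4-yn-3-ol sets C6, Red-Al/I2 sets Z-C4=C5, a Cu-mediated coupling builds the diene, Sharpless epoxidation sets the cis-2,3-oxirane, and an iodo-Wittig reaction sets C1=C10.
5. **Ring order:** dioxolane (bought) → oxirane → butenolide (RCM) → ten-membered carbocycle (key step) → dioxolane cleaved. The two acyl groups go on last.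

Key step: step 19

Assumption: the (R,R)-ProPhenol–zinc catalyst is taken to deliver the (S)-carbinol 3; if the sense of induction is the opposite, the (S,S)-ligand is used.

## Route

Step 1
Reactants: 1 acrolein; 2 propyne
Product: 3 (S)-hex-1-en-4-yn-3-ol
Conditions: Me2Zn, (R,R)-ProPhenol (10 mol %), Ph3P=O (20 mol %), toluene, 0 °C
Reagents that add atoms: none
Why: Zinc–ProPhenol asymmetric alkynylation of an enal, in which the dinuclear zinc complex binds the alkynylzinc and acrolein side by side and delivers the alkyne to one carbonyl face, setting C6 (S).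

Step 2
Reactants: 3 (S)-hex-1-en-4-yn-3-ol
Product: 4 (3S,4Z)-5-iodohexa-1,4-dien-3-ol
Conditions: Red-Al, THF, 0 °C → rt; EtOAc; then I2, −78 °C
Reagents that add atoms: iodine, II
Why: Hydroxyl-directed trans-hydroalumination of the propargylic alcohol and iodinolysis with retention put iodine on the distal carbon cis to the carbinol, which fixes the ring-cis (Z) geometry of C4=C5 and leaves the isolated vinyl group untouched.

Step 3
Reactants: 4 (3S,4Z)-5-iodohexa-1,4-dien-3-ol
Product: 5 (3S,4Z)-5-iodo-3-(triethylsilyloxy)hexa-1,4-diene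
Conditions: TESCl, imidazole, CH2Cl2, 0 °C
Reagents that add atoms: chlorotriethylsilane, CC[Si](Cl)(CC)CC
Why: Standard silylation masks the bis-allylic C6 carbinol, so that only the primary allylic alcohol directs the later epoxidation and the group can be removed ahead of a primary TBS ether.

Step 4
Reactants: 6 prop-2-yn-1-ol
Product: 7 (Z)-3-(tributylstannyl)prop-2-en-1-ol
Conditions: LiAlH4, THF, 0 °C → rt; then Bu3SnOTf, −78 °C → rt
Reagents that add atoms: tributyltin triflate, CCCC[Sn](CCCC)(CCCC)OS(=O)(=O)C(F)(F)F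
Why: trans-Hydroalumination through the cyclic alkoxyaluminate followed by Al→Sn exchange with retention gives the (Z)-alkenylstannane.

Step 5
Reactants: 5 (3S,4Z)-5-iodo-3-(triethylsilyloxy)hexa-1,4-diene; 7 (Z)-3-(tributylstannyl)prop-2-en-1-ol
Product: 8 (2Z,4Z,6S)-4-methyl-6-(triethylsilyloxy)octa-2,4,7-trien-1-ol
Conditions: CuTC (1.5 equiv), NMP, 0 °C → rt
Reagents that add atoms: none
Why: The copper(I) thiophene-2-carboxylate-mediated Stille-type (Liebeskind) coupling of an alkenyl iodide with an alkenylstannane is neutral and palladium-free and retains both sp2 configurations, giving the (2Z,4Z)-diene (C3–C4 bond).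

Step 6
Reactants: 8 (2Z,4Z,6S)-4-methyl-6-(triethylsilyloxy)octa-2,4,7-trien-1-ol
Product: 9 [(2R,3S)-3-[(2Z,4S)-4-(triethylsilyloxy)hexa-2,5-dien-2-yl]oxiran-2-yl]methanol
Conditions: Ti(OiPr)4, D-(−)-DET, t-BuOOH, 4 Å MS, CH2Cl2, −20 °C
Reagents that add atoms: tert-butyl hydroperoxide, CC(C)(C)OO
Why: In the Sharpless asymmetric epoxidation titanium binds the C1 hydroxyl so that only C2=C3 reacts, the syn-stereospecific oxygen transfer keeps the cis geometry, and D-(−)-tartrate selects the face that gives (2R,3S).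

Step 7
Reactants: 9 [(2R,3S)-3-[(2Z,4S)-4-(triethylsilyloxy)hexa-2,5-dien-2-yl]oxiran-2-yl]methanol
Product: 11 methyl (Z)-2-iodo-3-[(2R,3S)-3-[(2Z,4S)-4-(triethylsilyloxy)hexa-2,5-dien-2-yl]oxiran-2-yl]prop-2-enoate, via epoxy aldehyde 10 (not isolated)
Conditions: DMP, NaHCO3, CH2Cl2, 0 °C; then Ph3P=C(I)CO2Me (from Ph3P=CHCO2Me, NIS, CH2Cl2, −20 °C), 0 °C → rt
Reagents that add atoms: methyl (triphenylphosphoranylidene)acetate, COC(=O)C=P(c1ccccc1)(c1ccccc1)c1ccccc1; N-iodosuccinimide, O=C1CCC(=O)N1I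
Why: Dess–Martin oxidation followed in the same flask by the Wittig reaction of the stabilised iodo ylide puts the ester trans to C2, so the C–I bond of the (Z)-α-iodoenoate marks the place of C9, and no base able to epimerise the epoxy aldehyde is present.

Step 8
Reactants: 12 (+)-2,3-O-isopropylidene-L-threitol
Product: 13 [(4S,5S)-5-[(tert-butyldimethylsilyloxy)methyl]-2,2-dimethyl-1,3-dioxolan-4-yl]methanol
Conditions: NaH (1.0 equiv), THF, 0 °C; then TBSCl
Reagents that add atoms: tert-butyldimethylsilyl chloride, CC(C)(C)[Si](C)(C)Cl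
Why: Monosilylation of a symmetrical diol through its sparingly soluble monosodium alkoxide works here because C2 symmetry makes both ends equivalent, and both stereocentres come from the chiral pool.

Step 9
Reactants: 13 [(4S,5S)-5-[(tert-butyldimethylsilyloxy)methyl]-2,2-dimethyl-1,3-dioxolan-4-yl]methanol
Product: 14 (4R,5S)-5-[(tert-butyldimethylsilyloxy)methyl]-2,2-dimethyl-1,3-dioxolane-4-carboxylic acid
Conditions: TEMPO (cat.), PhI(OAc)2, MeCN/H2O, rt
Reagents that add atoms: water, O
Why: The oxoammonium (TEMPO/PhI(OAc)2) oxidation takes the primary alcohol through the aldehyde hydrate to the acid without touching the silyl ether or the acetal.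

Step 10
Reactants: 14 (4R,5S)-5-[(tert-butyldimethylsilyloxy)methyl]-2,2-dimethyl-1,3-dioxolane-4-carboxylic acid
Product: 15 1,3-dioxoisoindolin-2-yl (4R,5S)-5-[(tert-butyldimethylsilyloxy)methyl]-2,2-dimethyl-1,3-dioxolane-4-carboxylate
Conditions: N-hydroxyphthalimide, DIC, DMAP (cat.), CH2Cl2, rt
Reagents that add atoms: N-hydroxyphthalimide, O=C1c2ccccc2C(=O)N1O
Why: Carbodiimide esterification gives the redox-active ester that releases the C9 radical on one-electron reduction.

Step 11
Reactants: 11 methyl (Z)-2-iodo-3-[(2R,3S)-3-[(2Z,4S)-4-(triethylsilyloxy)hexa-2,5-dien-2-yl]oxiran-2-yl]prop-2-enoate; 15 redox-active ester of 14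
Product: 16 methyl (E)-2-[(4S,5S)-5-[(tert-butyldimethylsilyloxy)methyl]-2,2-dimethyl-1,3-dioxolan-4-yl]-3-[(2R,3S)-3-[(2Z,4S)-4-(triethylsilyloxy)hexa-2,5-dien-2-yl]oxiran-2-yl]prop-2-enoate
Conditions: NiCl2·6H2O (20 mol %), 2,2′-bipyridine, AgNO3 (0.3 equiv), DMF, (+)Mg/(−)RVC, constant current, rt
Reagents that add atoms: none
Why: In this nickel-electrocatalytic decarboxylative alkenylation (reductive coupling of a redox-active ester with an alkenyl iodide) the planar dioxolanyl radical at C9 is captured by the alkenylnickel(II) species anti to the CH2OTBS group on C8, which gives the trans-dioxolane (9S), and reductive elimination keeps the alkene geometry.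

Step 12
Reactants: 16 coupled bis-silyl ether
Product: 17 methyl (E)-2-[(4S,5S)-5-[(tert-butyldimethylsilyloxy)methyl]-2,2-dimethyl-1,3-dioxolan-4-yl]-3-[(2R,3S)-3-[(2Z,4S)-4-hydroxyhexa-2,5-dien-2-yl]oxiran-2-yl]prop-2-enoate
Conditions: HF·pyridine, pyridine, THF, 0 °C
Reagents that add atoms: none
Why: Buffered fluoride desilylation cleaves the TES ether much faster than the primary TBS ether and spares the oxirane and the acetal.

Step 13
Reactants: 18 2-(bromomethyl)acrylic acid
Product: 19 2-(phenylsulfonylmethyl)acrylic acid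
Conditions: PhSO2Na, MeOH, reflux
Reagents that add atoms: sodium benzenesulfinate, [Na+].[O-]S(=O)c1ccccc1
Why: S-alkylation of the sulfinate by the allylic bromide (SN2/SN2′, degenerate here) gives the allyl sulfone that later serves as the radical leaving group.

Step 14
Reactants: 17 C6 alcohol; 19 2-(phenylsulfonylmethyl)acrylic acid
Product: 20 C6 2-(phenylsulfonylmethyl)acrylate of 17 (configuration as in 17)
Conditions: DIC, DMAP (5 mol %), CH2Cl2, 0 °C
Reagents that add atoms: none
Why: Steglich esterification at oxygen leaves C6 untouched, and a low DMAP loading at low temperature limits SN2′ attack on the allyl sulfone.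

Step 15
Reactants: 20 C6 2-(phenylsulfonylmethyl)acrylate
Product: 21 methyl (E)-2-[(4S,5S)-5-[(tert-butyldimethylsilyloxy)methyl]-2,2-dimethyl-1,3-dioxolan-4-yl]-3-[(2R,3S)-3-[(Z)-1-[(2R)-5-oxo-4-(phenylsulfonylmethyl)-2,5-dihydrofuran-2-yl]prop-1-en-2-yl]oxiran-2-yl]prop-2-enoate
Conditions: Hoveyda–Grubbs II (10 mol %), CH2Cl2, 40 °C
Reagents that add atoms: none
Why: Ring-closing metathesis between the vinyl group and the 1,1-disubstituted acrylate closes the butenolide (C7=C11), the trisubstituted C4=C5 and C1=C10 alkenes are inert, and 40 °C stays below the temperature at which the cis-dialkenyloxirane would undergo a Cope rearrangement.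

Step 16
Reactants: 21 butenolide TBS ether
Product: 22 primary alcohol (as 21, CH2OH on C8)
Conditions: HF·pyridine, THF, 0 °C → rt
Reagents that add atoms: none
Why: Fluoride desilylation under non-basic conditions avoids deprotonation of the acidic γ-hydrogen (C6–H) of the butenolide.

Step 17
Reactants: 22 primary alcohol
Product: 23 carboxylic acid (as 21, CO2H on C8)
Conditions: TEMPO (cat.), PhI(OAc)2, CH2Cl2/H2O, rt
Reagents that add atoms: water, O
Why: The TEMPO/PhI(OAc)2 oxidation is neutral and chemoselective for the only alcohol, and epimerisation at C8 would not matter because this centre is planarised in step 19.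

Step 18
Reactants: 23 carboxylic acid
Product: 24 1,3-dioxoisoindolin-2-yl ester of 23
Conditions: N-hydroxyphthalimide, DIC, CH2Cl2, 0 °C → rt
Reagents that add atoms: N-hydroxyphthalimide, O=C1c2ccccc2C(=O)N1O
Why: Carbodiimide esterification without a nucleophilic catalyst installs the redox-active ester next to the radical acceptor.

Step 19
Reactants: 24 redox-active ester
Product: 25 methyl (1(10)E,4Z,2R,3S,6R,7S,8S,9S)-2,3-epoxy-8,9-(isopropylidenedioxy)-12-oxogermacra-1(10),4,11(13)-trien-12,6-olid-14-oate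
Conditions: Ru(bpy)3(PF6)2 (2 mol %), Hantzsch ester (1.5 equiv), CH2Cl2 (1 mM, slow addition of 24), blue LEDs, rt
Reagents that add atoms: none
Why: Proposed new method: one-electron reduction of the N-acyloxyphthalimide by Ru(I) releases CO2 and the nucleophilic 1,3-dioxolan-4-yl radical at C8, which adds to C7, the electrophilic β-carbon of the butenolide, and the tertiary α-acyl radical at C11 then expels PhSO2• by β-scission, so one operation forms C7–C8 and the C11=C13 methylene. The closest known reaction types are the intermolecular photoredox decarboxylative allylation of redox-active esters with 2-(sulfonylmethyl)acrylates and decarboxylative conjugate-addition macrocyclisations, and the use for a ten-membered carbocycle is new. The ring closes in a 10-exo-trig mode (attack on the alkene carbon that carries the tether, radical left on exocyclic C11), helped by the two Z-alkenes, the cis-oxirane and the two five-membered rings, which leave only four freely rotating bonds (C9–C10, C1–C2, C3–C4, C5–C6) between the reacting centres. C7 is controlled by C6 because the radical enters the butenolide face anti to the C5 alkenyl substituent (trans-lactone), and C8 is controlled by C9 because the planar dioxolanyl radical reacts anti to the C10 substituent (trans-dioxolane, 8β,9α), so the C8 configuration of 24 is irrelevant. The cyclisation has to beat hydrogen abstraction, intermolecular addition and 3-exo attack on the C1=C10 enoate, and this is secured by high dilution, the polarity match of radical and acceptor, the polarity mismatch and full substitution of C10, and the strong oxiranyl C–H bonds.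

Step 20
Reactants: 25 macrocyclic acetonide
Product: 26 methyl (1(10)E,4Z,2R,3S,6R,7R,8S,9S)-2,3-epoxy-8,9-dihydroxy-12-oxogermacra-1(10),4,11(13)-trien-12,6-olid-14-oate
Conditions: AcOH/H2O (4:1), 35 °C
Reagents that add atoms: none
Why: Acid-catalysed acetal hydrolysis should be easy for a trans-dioxolane fused to a medium ring, while the oxirane is deactivated at C2 by the enoate and weak acid avoids ionisation at C3.

Step 21
Reactants: 26 8,9-diol; 27 (R)-2-methylbutanoic acid
Product: 28 9-O-[(R)-2-methylbutanoyl] derivative of 26 (8-OH free)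
Conditions: 27 (1.05 equiv), DIC, DMAP (cat.), CH2Cl2, −20 °C
Reagents that add atoms: none
Why: In a Steglich esterification under kinetic control the first acyl group should go to O9, because C9–OH is allylic, flanked by planar C10 and hydrogen-bonded to the C14 ester, whereas C8–OH lies between two sp3 stereocentres next to the lactone.

Step 22
Reactants: 29 methyl angelate
Product: 30 (Z)-2-methylbut-2-en-1-ol
Conditions: LiAlH4, Et2O, 0 °C
Reagents that add atoms: none
Why: 1,2-Hydride reduction of the enoate proceeds without loss of the Z geometry.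

Step 23
Reactants: 30 (Z)-2-methylbut-2-en-1-ol
Product: 31 [(2R,3S)-2,3-dimethyloxiran-2-yl]methanol
Conditions: Ti(OiPr)4, D-(−)-DET, t-BuOOH, 4 Å MS, CH2Cl2, −20 °C
Reagents that add atoms: tert-butyl hydroperoxide, CC(C)(C)OO
Why: In the Sharpless asymmetric epoxidation D-(−)-tartrate sets both oxirane centres (2R,3S), and syn-stereospecific transfer keeps CH2OH and the C3 methyl group cis.

Step 24
Reactants: 31 [(2R,3S)-2,3-dimethyloxiran-2-yl]methanol
Product: 32 (2S,3S)-2,3-dimethyloxirane-2-carboxylic acid (epoxyangelic acid)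
Conditions: RuCl3 (cat.), NaIO4, MeCN/CCl4/H2O, rt
Reagents that add atoms: water, O
Why: Catalytic RuO4 oxidation takes the epoxy alcohol to the glycidic acid without touching the stereocentres, and the descriptor at C2 changes only by priority.

Step 25
Reactants: 28 9-O-[(R)-2-methylbutanoyl] 8-alcohol; 32 (2S,3S)-2,3-dimethyloxirane-2-carboxylic acid
Product: 33 target CNP0485260.1
Conditions: 2,4,6-trichlorobenzoyl chloride, Et3N, toluene; then 28, DMAP, rt
Reagents that add atoms: none
Why: The Yamaguchi esterification acylates the hindered C8 hydroxyl through the mixed anhydride at oxygen only, so no stereocentre is touched.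

## Compound list

1 | acrolein | C=CC=O | starting material
2 | propyne | CC#C | starting material
3 | (S)-hex-1-en-4-yn-3-ol | O[C@@H](C=C)C#CC | intermediate
4 | (3S,4Z)-5-iodohexa-1,4-dien-3-ol | O[C@@H](C=C)/C=C(/C)I | intermediate
5 | (3S,4Z)-5-iodo-3-(triethylsilyloxy)hexa-1,4-diene | CC[Si](CC)(CC)O[C@@H](C=C)/C=C(/C)I | intermediate
6 | prop-2-yn-1-ol | C#CCO | starting material
7 | (Z)-3-(tributylstannyl)prop-2-en-1-ol | OC/C=C\[Sn](CCCC)(CCCC)CCCC | intermediate
8 | (2Z,4Z,6S)-4-methyl-6-(triethylsilyloxy)octa-2,4,7-trien-1-ol | CC[Si](CC)(CC)O[C@@H](C=C)/C=C(/C)\C=C/CO | intermediate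
9 | [(2R,3S)-3-[(2Z,4S)-4-(triethylsilyloxy)hexa-2,5-dien-2-yl]oxiran-2-yl]methanol | CC[Si](CC)(CC)O[C@@H](C=C)/C=C(/C)[C@@H]1O[C@@H]1CO | intermediate
10 | (2S,3S)-3-[(2Z,4S)-4-(triethylsilyloxy)hexa-2,5-dien-2-yl]oxirane-2-carbaldehyde | CC[Si](CC)(CC)O[C@@H](C=C)/C=C(/C)[C@@H]1O[C@@H]1C=O | intermediate
11 | methyl (Z)-2-iodo-3-[(2R,3S)-3-[(2Z,4S)-4-(triethylsilyloxy)hexa-2,5-dien-2-yl]oxiran-2-yl]prop-2-enoate | CC[Si](CC)(CC)O[C@@H](C=C)/C=C(/C)[C@@H]1O[C@@H]1/C=C(/C(=O)OC)I | intermediate
12 | (+)-2,3-O-isopropylidene-L-threitol, (4S,5S)-2,2-dimethyl-1,3-dioxolane-4,5-dimethanol | OC[C@@H]1OC(C)(C)O[C@H]1CO | starting material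
13 | [(4S,5S)-5-[(tert-butyldimethylsilyloxy)methyl]-2,2-dimethyl-1,3-dioxolan-4-yl]methanol | OC[C@@H]1OC(C)(C)O[C@H]1CO[Si](C)(C)C(C)(C)C | intermediate
14 | (4R,5S)-5-[(tert-butyldimethylsilyloxy)methyl]-2,2-dimethyl-1,3-dioxolane-4-carboxylic acid | OC(=O)[C@@H]1OC(C)(C)O[C@H]1CO[Si](C)(C)C(C)(C)C | intermediate
15 | 1,3-dioxoisoindolin-2-yl ester of 14 | O=C(ON1C(=O)c2ccccc2C1=O)[C@@H]1OC(C)(C)O[C@H]1CO[Si](C)(C)C(C)(C)C | intermediate
16 | methyl (E)-2-[(4S,5S)-5-[(tert-butyldimethylsilyloxy)methyl]-2,2-dimethyl-1,3-dioxolan-4-yl]-3-[(2R,3S)-3-[(2Z,4S)-4-(triethylsilyloxy)hexa-2,5-dien-2-yl]oxiran-2-yl]prop-2-enoate | CC[Si](CC)(CC)O[C@@H](C=C)/C=C(/C)[C@@H]1O[C@@H]1/C=C(/C(=O)OC)[C@@H]1OC(C)(C)O[C@H]1CO[Si](C)(C)C(C)(C)C | intermediate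
17 | C6 alcohol, as 16 with 4-hydroxy in place of 4-(triethylsilyloxy) | O[C@@H](C=C)/C=C(/C)[C@@H]1O[C@@H]1/C=C(/C(=O)OC)[C@@H]1OC(C)(C)O[C@H]1CO[Si](C)(C)C(C)(C)C | intermediate
18 | 2-(bromomethyl)acrylic acid | C=C(CBr)C(=O)O | starting material
19 | 2-(phenylsulfonylmethyl)acrylic acid | C=C(CS(=O)(=O)c1ccccc1)C(=O)O | intermediate
20 | C6 2-(phenylsulfonylmethyl)acrylate of 17 | C=C(CS(=O)(=O)c1ccccc1)C(=O)O[C@@H](C=C)/C=C(/C)[C@@H]1O[C@@H]1/C=C(/C(=O)OC)[C@@H]1OC(C)(C)O[C@H]1CO[Si](C)(C)C(C)(C)C | intermediate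
21 | (6R)-3-(phenylsulfonylmethyl)butenolide, CH2OTBS on C8 | O=C1O[C@H](/C=C(/C)[C@@H]2O[C@@H]2/C=C(/C(=O)OC)[C@@H]2OC(C)(C)O[C@H]2CO[Si](C)(C)C(C)(C)C)C=C1CS(=O)(=O)c1ccccc1 | intermediate
22 | as 21, CH2OH on C8 | O=C1O[C@H](/C=C(/C)[C@@H]2O[C@@H]2/C=C(/C(=O)OC)[C@@H]2OC(C)(C)O[C@H]2CO)C=C1CS(=O)(=O)c1ccccc1 | intermediate
23 | as 21, CO2H on C8 | O=C1O[C@H](/C=C(/C)[C@@H]2O[C@@H]2/C=C(/C(=O)OC)[C@@H]2OC(C)(C)O[C@H]2C(=O)O)C=C1CS(=O)(=O)c1ccccc1 | intermediate
24 | 1,3-dioxoisoindolin-2-yl ester of 23 | O=C1O[C@H](/C=C(/C)[C@@H]2O[C@@H]2/C=C(/C(=O)OC)[C@@H]2OC(C)(C)O[C@H]2C(=O)ON2C(=O)c3ccccc3C2=O)C=C1CS(=O)(=O)c1ccccc1 | intermediate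
25 | 8,9-O-isopropylidene germacranolide (2R,3S,6R,7S,8S,9S; 1(10)E,4Z) | C=C1C(=O)O[C@@H]2/C=C(/C)[C@@H]3O[C@@H]3/C=C(/C(=O)OC)[C@@H]3OC(C)(C)O[C@H]3[C@@H]12 | intermediate
26 | 8β,9α-diol | C=C1C(=O)O[C@@H]2/C=C(/C)[C@@H]3O[C@@H]3/C=C(/C(=O)OC)[C@H](O)[C@@H](O)[C@@H]12 | intermediate
27 | (R)-2-methylbutanoic acid | CC[C@@H](C)C(=O)O | starting material
28 | 9-O-[(R)-2-methylbutanoyl]-8-ol | C=C1C(=O)O[C@@H]2/C=C(/C)[C@@H]3O[C@@H]3/C=C(/C(=O)OC)[C@H](OC(=O)[C@H](C)CC)[C@@H](O)[C@@H]12 | intermediate
29 | methyl angelate, methyl (Z)-2-methylbut-2-enoate | C/C=C(/C)C(=O)OC | starting material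
30 | (Z)-2-methylbut-2-en-1-ol | C/C=C(/C)CO | intermediate
31 | [(2R,3S)-2,3-dimethyloxiran-2-yl]methanol | OC[C@@]1(C)O[C@H]1C | intermediate
32 | (2S,3S)-2,3-dimethyloxirane-2-carboxylic acid | OC(=O)[C@@]1(C)O[C@H]1C | intermediate
33 | CNP0485260.1 | C=C1C(=O)O[C@@H]2/C=C(/C)[C@@H]3O[C@@H]3/C=C(/C(=O)OC)[C@H](OC(=O)[C@H](C)CC)[C@@H](OC(=O)[C@@]3(C)O[C@H]3C)[C@@H]12 | target

## Step count

- **Total step count:** 25.
- **Longest linear sequence:** 17 steps (1, 2, 3, 5, 6, 7, 11, 12, 14, 15, 16, 17, 18, 19, 20, 21, 25).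

## Steps most likely to fail

**1. Step 19 (Proposed new method).**
- What may go wrong: the ten-membered closure may be too slow. The C8 radical could then be quenched by hydrogen abstraction or add intermolecularly. It could also attack C10 in a 3-exo mode, with the oxirane then opening. The facial preference at C8 may erode because the acceptor is tethered through the very substituent that should shield one face.
- Scope of the fallback: it uses known chemistry only, sets out from 11 and comes back at 33.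
- Building the C9 carbinol and its ester: a Nozaki–Hiyama–Kishi coupling of 11 (CrCl2, cat. NiCl2, DMSO) with commercial (R)-2,3-O-isopropylideneglyceraldehyde should give the Felkin–Anh (8,9-anti) allylic alcohol F1. Steglich esterification with 27 gives the C9 2-methylbutanoate F2.
- Building the butenolide: HF·pyridine frees the C6 carbinol F3. Esterification with acid 18 (DIC) gives the 2-(bromomethyl)acrylate F4. Ring-closing metathesis gives the 3-(bromomethyl)butenolide F5.
- Ring closure and inversion: periodic acid cleaves the terminal acetonide through the diol F6 to the C8 aldehyde F7. An intramolecular chromium(II) Barbier allylation, the established way to close germacranolide and cembranolide rings, forms C7–C8 through the chair transition state of the E-configured cyclic allylmetal and should give the 7,8-anti (8α) alcohol F8. A Mitsunobu esterification with 32 inverts C8 and gives 33.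

**2. Step 11.**
- What may go wrong: the α-iodoenoate may be reduced at the cathode, low-valent nickel may ionise the vinyl oxirane, and the alkene geometry may be lost through an oxygen-bound nickel allenolate.
- Scope of the fallback: it replaces the radical coupling by a carbonyl addition, sets out from 11 and comes back at 16.
- Sequence: iodine–magnesium exchange (i-PrMgCl·LiCl, −78 °C) is followed by Cram-chelate addition (MgBr2·OEt2) to (S)-3-(tert-butyldimethylsilyloxy)-2-(4-methoxybenzyloxy)propanal F9, a glyceraldehyde derivative that has to be made separately. This should give the 8,9-syn allylic alcohol F10. DDQ removes the PMB group to give the diol F11, and 2,2-dimethoxypropane/PPTS closes the trans-dioxolane of 16.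

**3. Step 21.**
- What may go wrong: the two secondary hydroxyls may be poorly discriminated, and the acyl group may migrate between O9 and O8.
- Scope of the fallback: it distinguishes the two positions by oxidation state instead of by rate, sets out from 26 and comes back at 33.
- Sequence: MnO2 oxidises only the allylic C9 carbinol to the 8-hydroxy-9-ketone F12. Yamaguchi esterification with 32 gives the 9-keto 8-epoxyangelate F13. A reagent-controlled CBS 1,2-reduction gives the 9α-alcohol F14, and Steglich esterification with 27 gives 33.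

## Further compounds

F1 | step 19 | NHK adduct, 9-OH, 8,9-anti, terminal acetonide | CC[Si](CC)(CC)O[C@@H](C=C)/C=C(/C)[C@@H]1O[C@@H]1/C=C(/C(=O)OC)[C@H](O)[C@H]1COC(C)(C)O1
F2 | step 19 | C9 (R)-2-methylbutanoate of F1 | CC[Si](CC)(CC)O[C@@H](C=C)/C=C(/C)[C@@H]1O[C@@H]1/C=C(/C(=O)OC)[C@H](OC(=O)[C@H](C)CC)[C@H]1COC(C)(C)O1
F3 | step 19 | C6 alcohol from F2 | O[C@@H](C=C)/C=C(/C)[C@@H]1O[C@@H]1/C=C(/C(=O)OC)[C@H](OC(=O)[C@H](C)CC)[C@H]1COC(C)(C)O1
F4 | step 19 | C6 2-(bromomethyl)acrylate of F3 | C=C(CBr)C(=O)O[C@@H](C=C)/C=C(/C)[C@@H]1O[C@@H]1/C=C(/C(=O)OC)[C@H](OC(=O)[C@H](C)CC)[C@H]1COC(C)(C)O1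
F5 | step 19 | 3-(bromomethyl)butenolide | O=C1O[C@H](/C=C(/C)[C@@H]2O[C@@H]2/C=C(/C(=O)OC)[C@H](OC(=O)[C@H](C)CC)[C@H]2COC(C)(C)O2)C=C1CBr
F6 | step 19 | terminal diol from F5 | O=C1O[C@H](/C=C(/C)[C@@H]2O[C@@H]2/C=C(/C(=O)OC)[C@H](OC(=O)[C@H](C)CC)[C@H](O)CO)C=C1CBr
F7 | step 19 | C8 aldehyde | O=C1O[C@H](/C=C(/C)[C@@H]2O[C@@H]2/C=C(/C(=O)OC)[C@H](OC(=O)[C@H](C)CC)C=O)C=C1CBr
F8 | step 19 | 8-epi-28 (8α-alcohol) | C=C1C(=O)O[C@@H]2/C=C(/C)[C@@H]3O[C@@H]3/C=C(/C(=O)OC)[C@H](OC(=O)[C@H](C)CC)[C@H](O)[C@@H]12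
F9 | step 11 | (S)-3-(tert-butyldimethylsilyloxy)-2-(4-methoxybenzyloxy)propanal | O=C[C@@H](OCc1ccc(OC)cc1)CO[Si](C)(C)C(C)(C)C
F10 | step 11 | 8,9-syn allylic alcohol, 8-OPMB | CC[Si](CC)(CC)O[C@@H](C=C)/C=C(/C)[C@@H]1O[C@@H]1/C=C(/C(=O)OC)[C@H](O)[C@@H](OCc1ccc(OC)cc1)CO[Si](C)(C)C(C)(C)C
F11 | step 11 | 8,9-syn diol | CC[Si](CC)(CC)O[C@@H](C=C)/C=C(/C)[C@@H]1O[C@@H]1/C=C(/C(=O)OC)[C@H](O)[C@@H](O)CO[Si](C)(C)C(C)(C)C
F12 | step 21 | 8β-hydroxy-9-ketone | C=C1C(=O)O[C@@H]2/C=C(/C)[C@@H]3O[C@@H]3/C=C(/C(=O)OC)C(=O)[C@@H](O)[C@@H]12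
F13 | step 21 | 9-keto 8-epoxyangelate | C=C1C(=O)O[C@@H]2/C=C(/C)[C@@H]3O[C@@H]3/C=C(/C(=O)OC)C(=O)[C@@H](OC(=O)[C@@]3(C)O[C@H]3C)[C@@H]12
F14 | step 21 | 9α-hydroxy 8-epoxyangelate | C=C1C(=O)O[C@@H]2/C=C(/C)[C@@H]3O[C@@H]3/C=C(/C(=O)OC)[C@H](O)[C@@H](OC(=O)[C@@]3(C)O[C@H]3C)[C@@H]12
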